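**Plan**

- Retrosynthesis first cuts C3–C(aroyl) and C1–geranyl, which are formed by vinylic and bridgehead lithiation, leaving 5-geranyl-8,8-dimethyl-7-prenylbicyclo[3.3.1]nonane-2,4,9-trione.
- The C1–C8 bond is cut next and C8 is returned to C9. The C9 ketone lies between C1 and the quaternary C8, so ring B contracts to a cyclopentane in which C9 is a tertiary carbinol bonded to C8 and C1 is the α′-methylene of an enolised 1,3-dione; an oxidant can expand this cis-fused hydroxy dione back to the bridged trione.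
- The fused six-membered ring is cut at C9–C1 (aldol) and C5–C4 (acylation), which removes the four carbons of diketene. Cuts at C5–geranyl, the prenyl C=C, C8–CH3 and C7–CH2 lead to 2-methylcyclopent-2-en-1-one.
- Forward order: cyclopentane (bought), fused dione ring by diketene annulation, ring B by ring expansion, then O-methylation, C1 geranylation, C3 aroylation and deprotection.
- Stereochemistry: C7 comes from a copper-catalysed asymmetric conjugate addition, C5 from acylation anti to the C7 prenyl group, the C9 carbinol from the forced cis ring fusion, and C1 from the geometry of the bicycle. Both E-olefins come from geranyl bromide.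

Key step: step 6

Remark: atom labels C1–C9 are those of the bicyclo[3.3.1]nonane core of the target and are kept for the same atoms in all earlier intermediates; enolised diones are written in one tautomeric form.
Assumption: the sense of induction in step 1 is set by the choice of ligand antipode (both are sold); the antipode that leads to the 3S ketone is used.

**Step 1**
Reactants: 1 2-methylcyclopent-2-en-1-one; 2 (1,3-dioxolan-2-ylmethyl)magnesium bromide (commercial THF solution)
Product: 4 (S)-3-(1,3-dioxolan-2-ylmethyl)-2,2-dimethylcyclopentan-1-one, via bromomagnesium enolate 3 (not isolated)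
Conditions: CuBr·SMe2 (5 mol %), 1-[2-(dicyclohexylphosphino)ferrocenyl]ethyldiphenylphosphine (6 mol %, single antipode), t-BuOMe, −78 °C, slow addition of 2; then MeI, DMPU, −78 → 0 °C
Reagents that add atoms: (1,3-dioxolan-2-ylmethyl)magnesium bromide (2), Br[Mg]CC1OCCO1; iodomethane, CI
Why: Copper-catalysed asymmetric conjugate addition of a primary Grignard reagent to 2-methylcyclopentenone sets C7 by enantioface selection under the ferrocenyl diphosphine, and the regiodefined magnesium enolate is C-methylated in the same flask (tandem conjugate addition–enolate alkylation) to give the C8 gem-dimethyl carbon.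

**Step 2**
Reactants: 4 (S)-3-(1,3-dioxolan-2-ylmethyl)-2,2-dimethylcyclopentan-1-one
Product: 5 (S)-2-(2,2-dimethyl-3-oxocyclopentyl)acetaldehyde
Conditions: 1 M aq. HCl, THF, rt
Reagents that add atoms: water, O
Why: Acid-catalysed acetal hydrolysis frees the aldehyde; the stereocentre carries no enolisable hydrogen and the keto aldehyde can only aldolise to strained rings.

**Step 3**
Reactants: 5 (S)-2-(2,2-dimethyl-3-oxocyclopentyl)acetaldehyde
Product: 6 (S)-2,2-dimethyl-3-(3-methylbut-2-en-1-yl)cyclopentan-1-one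
Conditions: i-PrPPh3I, n-BuLi, THF, 0 °C; then 5, −78 → 0 °C
Reagents that add atoms: isopropyltriphenylphosphonium iodide, CC(C)[P+](c1ccccc1)(c1ccccc1)c1ccccc1.[I-]
Why: Wittig olefination with the non-stabilised isopropylidene ylide is far faster at the aldehyde than at the neopentyl-type ketone and completes the prenyl group, with no olefin geometry to control.

**Step 4**
Reactants: 6 (S)-2,2-dimethyl-3-(3-methylbut-2-en-1-yl)cyclopentan-1-one; 7 geranyl bromide
Product: 9 (3R,5RS)-5-[(2E)-3,7-dimethylocta-2,6-dien-1-yl]-2,2-dimethyl-3-(3-methylbut-2-en-1-yl)cyclopentan-1-one, via lithium enolate 8 (not isolated)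
Conditions: LDA (lithium diisopropylamide), THF, −78 °C; then 7, DMPU, −78 → −20 °C
Reagents that add atoms: geranyl bromide (7), CC(C)=CCC/C(C)=C/CBr
Why: Ketone enolate alkylation can occur only at C5 because C8 is quaternary, the SN2 reaction keeps the E-olefin, and the C5 epimer mixture is harmless since this centre is enolised again in step 5.

**Step 5**
Reactants: 9 (3R,5RS)-5-geranyl-2,2-dimethyl-3-prenylcyclopentan-1-one; 10 diketene
Product: 13 (2R,3aS,7aR)-3a-[(2E)-3,7-dimethylocta-2,6-dien-1-yl]-4,7a-dihydroxy-1,1-dimethyl-2-(3-methylbut-2-en-1-yl)-1,2,3,3a,7,7a-hexahydro-6H-inden-6-one, via lithium enolate 11 (not isolated), via acetoacetyl enolate 12 (not isolated)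
Conditions: LiTMP (lithium 2,2,6,6-tetramethylpiperidide), THF, −78 °C; then 10, −78 → −40 °C; sat. aq. NH4Cl
Reagents that add atoms: diketene (10), C=C1CC(=O)O1
Why: In this diketene annulation the tetrasubstituted enolate opens the β-lactone by C-acylation on the face anti to the C7 prenyl group (setting C5 with geranyl cis to prenyl), and the terminal enolate so released adds to the C9 ketone in an intramolecular aldol reaction whose tether enforces the cis ring fusion (C9–OH cis to the C5 geranyl).

**Step 6**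
Reactants: 13 cis-fused hydroxy dione (enol form)
Product: 15 (1R,5S,7R)-5-[(2E)-3,7-dimethylocta-2,6-dien-1-yl]-4-hydroxy-8,8-dimethyl-7-(3-methylbut-2-en-1-yl)bicyclo[3.3.1]non-3-ene-2,9-dione, via C1 iodane 14 (not isolated)
Conditions: PhI(OAc)2, KOH, MeOH, −30 → 0 °C; then 1 M aq. HCl to pH 3, 0 °C
Reagents that add atoms: none
Why: KOH in MeOH converts PhI(OAc)2 into PhI(OMe)2 and the hydroxy dione into its enolate and alkoxide; trivalent iodine passes to the extended enolate so that C1 carries the methoxy(phenyl)iodanyl group (14, reached directly or by allylic shift of iodine from C3), and as PhI departs reductively from C1 the C9 alkoxide pushes the C9–C8 bond onto C1 while C9 becomes the bridging ketone. The closest known reaction type is the iodane-mediated oxidative semipinacol (1,2-alkyl shift) ring expansion of fused hydroxy 1,3-diones to bicyclo[3.3.1]nonane-2,4,9-triones, used here on a close analogue. Ring B is not closed by a cyclisation; it arises by one-carbon enlargement of the cyclopentane (C1 is inserted between C9 and C8), which turns the fused bicycle into the bridged one. The new stereocentre C1 is fixed by the suprafacial shift, because C8 can reach C1 only on the ring face where it already sits at C9, the sole configuration a bicyclo[3.3.1]nonane bridge allows; C5 and C7 are untouched. The step needs C8 to migrate in preference to C5, to epoxide closure by the alkoxide and to methoxide capture at C1: C8 is an electron-rich quaternary carbon that the cis-fused frame can hold antiperiplanar to the C1–I bond, C5 bears the electron-withdrawing C4 carbonyl, and the low temperature holds back retro-aldol cleavage of C9–C1.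

**Step 7**
Reactants: 15 bicyclic trione (enol form)
Product: 16 (1R,5S,7R)-5-[(2E)-3,7-dimethylocta-2,6-dien-1-yl]-4-methoxy-8,8-dimethyl-7-(3-methylbut-2-en-1-yl)bicyclo[3.3.1]non-3-ene-2,9-dione
Conditions: TMSCHN2, toluene/MeOH (4:1), 0 °C
Reagents that add atoms: (trimethylsilyl)diazomethane, C[Si](C)(C)C=[N+]=[N-]
Why: O-Methylation of the vinylogous acid by diazomethane released from TMSCHN2 in methanol should favour the C4 oxygen because the C2 oxygen lies under the C8 gem-dimethyl group, and any C2 methyl ether is separated and returned to 15 by mild acid hydrolysis.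

**Step 8**
Reactants: 16 C4 methyl enol ether; 7 geranyl bromide
Product: 18 (1R,5S,7R)-1,5-bis[(2E)-3,7-dimethylocta-2,6-dien-1-yl]-4-methoxy-8,8-dimethyl-7-(3-methylbut-2-en-1-yl)bicyclo[3.3.1]non-3-ene-2,9-dione, via bridgehead organolithium 17 (not isolated)
Conditions: LiTMP, THF, −78 °C; then 7, −78 → −30 °C
Reagents that add atoms: geranyl bromide (7), CC(C)=CCC/C(C)=C/CBr
Why: Bridgehead lithiation–alkylation of a bicyclo[3.3.1]nonanetrione enol ether removes C1–H, which is α′ to the C2 carbonyl and α to the C9 ketone and lies in the plane of the chelating C2 oxygen, and the pyramidal bridgehead carbanion can be alkylated by the primary allylic bromide only with retention.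

**Step 9**
Reactants: 19 3,4-dihydroxybenzoic acid
Product: 20 tert-butyldimethylsilyl 3,4-bis(tert-butyldimethylsilyloxy)benzoate
Conditions: TBSCl (3.5 equiv), imidazole, DMF, rt
Reagents that add atoms: tert-butyldimethylsilyl chloride, CC(C)(C)[Si](C)(C)Cl
Why: Imidazole-promoted exhaustive silylation protects both phenols and gives the silyl ester needed for acid chloride formation without free acid.

**Step 10**
Reactants: 20 tris-silylated acid
Product: 21 3,4-bis(tert-butyldimethylsilyloxy)benzoyl chloride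
Conditions: (COCl)2, DMF (cat.), CH2Cl2, 0 °C → rt
Reagents that add atoms: oxalyl chloride, O=C(Cl)C(=O)Cl
Why: The Vilsmeier-type chloroiminium reagent converts the silyl ester directly into the acid chloride under neutral conditions, so the aryl silyl ethers survive.

**Step 11**
Reactants: 18 C1-geranylated enol ether; 21 3,4-bis(tert-butyldimethylsilyloxy)benzoyl chloride
Product: 23 (1S,5S,7R)-3-[3,4-bis(tert-butyldimethylsilyloxy)benzoyl]-1,5-bis[(2E)-3,7-dimethylocta-2,6-dien-1-yl]-4-methoxy-8,8-dimethyl-7-(3-methylbut-2-en-1-yl)bicyclo[3.3.1]non-3-ene-2,9-dione, via C3 vinyllithium 22 (not isolated)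
Conditions: LiTMP, THF, −78 °C; then 21, −78 → −40 °C
Reagents that add atoms: 3,4-bis(tert-butyldimethylsilyloxy)benzoyl chloride (21), CC(C)(C)[Si](C)(C)Oc1ccc(C(=O)Cl)cc1O[Si](C)(C)C(C)(C)C
Why: α-Lithiation of the β-methoxy enone at C3, the only acidic C–H left, followed by C-acylation with the acid chloride is the standard way to place the C3 aroyl group on this class of bicyclic enol ethers.

**Step 12**
Reactants: 23 protected precursor
Product: 24 (1S,5S,7R)-3-(3,4-dihydroxybenzoyl)-1,5-bis[(2E)-3,7-dimethylocta-2,6-dien-1-yl]-4-hydroxy-8,8-dimethyl-7-(3-methylbut-2-en-1-yl)bicyclo[3.3.1]non-3-ene-2,9-dione (CNP0178719.1)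
Conditions: LiOH·H2O, 1,4-dioxane/H2O (degassed, Ar), 90 °C; then 1 M aq. HCl to pH 3–4, 0 °C
Reagents that add atoms: lithium hydroxide, [Li+].[OH-]
Why: Hydroxide adds to C4 of the doubly activated β-methoxy enone and expels methoxide (addition–elimination hydrolysis of the vinylogous ester) and in the same flask cleaves the two base-labile aryl silyl ethers, with no stereocentre able to enolise.

**Compound list**

1 | 2-methylcyclopent-2-en-1-one | CC1=CCCC1=O | starting material
2 | (1,3-dioxolan-2-ylmethyl)magnesium bromide | Br[Mg]CC1OCCO1 | starting material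
3 | bromomagnesium (S)-3-(1,3-dioxolan-2-ylmethyl)-2-methylcyclopent-1-en-1-olate | CC1=C(O[Mg]Br)CC[C@H]1CC2OCCO2 | intermediate
4 | (S)-3-(1,3-dioxolan-2-ylmethyl)-2,2-dimethylcyclopentan-1-one | O=C1CC[C@@H](CC2OCCO2)C1(C)C | intermediate
5 | (S)-2-(2,2-dimethyl-3-oxocyclopentyl)acetaldehyde | O=C1CC[C@@H](CC=O)C1(C)C | intermediate
6 | (S)-2,2-dimethyl-3-(3-methylbut-2-en-1-yl)cyclopentan-1-one | O=C1CC[C@@H](CC=C(C)C)C1(C)C | intermediate
7 | geranyl bromide, (2E)-1-bromo-3,7-dimethylocta-2,6-diene | CC(C)=CCC/C(C)=C/CBr | starting material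
8 | lithium (4R)-5,5-dimethyl-4-(3-methylbut-2-en-1-yl)cyclopent-1-en-1-olate | [Li]OC1=CC[C@@H](CC=C(C)C)C1(C)C | intermediate
9 | (3R,5RS)-5-[(2E)-3,7-dimethylocta-2,6-dien-1-yl]-2,2-dimethyl-3-(3-methylbut-2-en-1-yl)cyclopentan-1-one (C5 epimers) | O=C1C(C/C=C(\C)CCC=C(C)C)C[C@@H](CC=C(C)C)C1(C)C | intermediate
10 | diketene, 4-methylideneoxetan-2-one | C=C1CC(=O)O1 | starting material
11 | lithium (4R)-2-[(2E)-3,7-dimethylocta-2,6-dien-1-yl]-5,5-dimethyl-4-(3-methylbut-2-en-1-yl)cyclopent-1-en-1-olate | [Li]OC1=C(C/C=C(\C)CCC=C(C)C)C[C@@H](CC=C(C)C)C1(C)C | intermediate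
12 | lithium 4-{(1S,4R)-1-[(2E)-3,7-dimethylocta-2,6-dien-1-yl]-3,3-dimethyl-4-(3-methylbut-2-en-1-yl)-2-oxocyclopentyl}-4-oxobut-1-en-2-olate | C=C(O[Li])CC(=O)[C@]1(C/C=C(\C)CCC=C(C)C)C[C@@H](CC=C(C)C)C(C)(C)C1=O | intermediate
13 | (2R,3aS,7aR)-3a-[(2E)-3,7-dimethylocta-2,6-dien-1-yl]-4,7a-dihydroxy-1,1-dimethyl-2-(3-methylbut-2-en-1-yl)-1,2,3,3a,7,7a-hexahydro-6H-inden-6-one (cis-fused; enol of the 7a-hydroxy-4,6-dione; geranyl, OH and prenyl on one face) | CC(C)=CCC/C(C)=C/C[C@@]12C[C@@H](CC=C(C)C)C(C)(C)[C@]1(O)CC(=O)C=C2O | intermediate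
14 | C1-[methoxy(phenyl)-λ3-iodanyl] derivative of 13 (indene position 7, epimers at that carbon) | CC(C)=CCC/C(C)=C/C[C@@]12C[C@@H](CC=C(C)C)C(C)(C)[C@]1(O)C(I(OC)c3ccccc3)C(=O)C=C2O | intermediate
15 | (1R,5S,7R)-5-[(2E)-3,7-dimethylocta-2,6-dien-1-yl]-4-hydroxy-8,8-dimethyl-7-(3-methylbut-2-en-1-yl)bicyclo[3.3.1]non-3-ene-2,9-dione (enol of the 2,4,9-trione; C1–H; C7 prenyl exo, anti to the C2–C4 bridge) | CC(C)=CCC/C(C)=C/C[C@]12C[C@@H](CC=C(C)C)C(C)(C)[C@H](C(=O)C=C1O)C2=O | intermediate
16 | (1R,5S,7R)-5-[(2E)-3,7-dimethylocta-2,6-dien-1-yl]-4-methoxy-8,8-dimethyl-7-(3-methylbut-2-en-1-yl)bicyclo[3.3.1]non-3-ene-2,9-dione | CC(C)=CCC/C(C)=C/C[C@]12C[C@@H](CC=C(C)C)C(C)(C)[C@H](C(=O)C=C1OC)C2=O | intermediate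
17 | C1-lithio derivative of 16 (bridgehead organolithium) | CC(C)=CCC/C(C)=C/C[C@]12C[C@@H](CC=C(C)C)C(C)(C)[C@]([Li])(C(=O)C=C1OC)C2=O | intermediate
18 | (1R,5S,7R)-1,5-bis[(2E)-3,7-dimethylocta-2,6-dien-1-yl]-4-methoxy-8,8-dimethyl-7-(3-methylbut-2-en-1-yl)bicyclo[3.3.1]non-3-ene-2,9-dione | CC(C)=CCC/C(C)=C/C[C@]12C[C@@H](CC=C(C)C)C(C)(C)[C@](C/C=C(\C)CCC=C(C)C)(C(=O)C=C1OC)C2=O | intermediate
19 | 3,4-dihydroxybenzoic acid | O=C(O)c1ccc(O)c(O)c1 | starting material
20 | tert-butyldimethylsilyl 3,4-bis(tert-butyldimethylsilyloxy)benzoate | CC(C)(C)[Si](C)(C)OC(=O)c1ccc(O[Si](C)(C)C(C)(C)C)c(O[Si](C)(C)C(C)(C)C)c1 | intermediate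
21 | 3,4-bis(tert-butyldimethylsilyloxy)benzoyl chloride | CC(C)(C)[Si](C)(C)Oc1ccc(C(=O)Cl)cc1O[Si](C)(C)C(C)(C)C | intermediate
22 | C3-lithio derivative of 18 (vinyllithium) | CC(C)=CCC/C(C)=C/C[C@]12C[C@@H](CC=C(C)C)C(C)(C)[C@](C/C=C(\C)CCC=C(C)C)(C(=O)C([Li])=C1OC)C2=O | intermediate
23 | (1S,5S,7R)-3-[3,4-bis(tert-butyldimethylsilyloxy)benzoyl]-1,5-bis[(2E)-3,7-dimethylocta-2,6-dien-1-yl]-4-methoxy-8,8-dimethyl-7-(3-methylbut-2-en-1-yl)bicyclo[3.3.1]non-3-ene-2,9-dione | CC(C)=CCC/C(C)=C/C[C@]12C[C@@H](CC=C(C)C)C(C)(C)[C@](C/C=C(\C)CCC=C(C)C)(C(=O)C(C(=O)c3ccc(O[Si](C)(C)C(C)(C)C)c(O[Si](C)(C)C(C)(C)C)c3)=C1OC)C2=O | intermediate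
24 | (1S,5S,7R)-3-(3,4-dihydroxybenzoyl)-1,5-bis[(2E)-3,7-dimethylocta-2,6-dien-1-yl]-4-hydroxy-8,8-dimethyl-7-(3-methylbut-2-en-1-yl)bicyclo[3.3.1]non-3-ene-2,9-dione | CC(C)=CCC/C(C)=C/C[C@]12C[C@@H](CC=C(C)C)C(C)(C)[C@](C/C=C(\C)CCC=C(C)C)(C(=O)C(C(=O)c3ccc(O)c(O)c3)=C1O)C2=O | target

Total step count: 12
Longest linear sequence: 10 steps (steps 1–8, 11 and 12; steps 9 and 10 make the acid chloride in a side branch)

**Steps most likely to fail**

Step 8. The base may remove the vinylic C3 hydrogen faster than the C1 bridgehead hydrogen, which is shielded by the C8 gem-dimethyl group, so that geranyl ends up on C3 or 16 is returned. The fallback sets out from 16 and masks C3 first. LiTMP added to 16 in the presence of TMSCl (THF, −78 °C, in situ quench) should give (1S,5S,7R)-5-geranyl-4-methoxy-8,8-dimethyl-7-prenyl-3-(trimethylsilyl)bicyclo[3.3.1]non-3-ene-2,9-dione F1. With C3 blocked, LDA (THF, −78 °C) can remove only the bridgehead hydrogen, and geranyl bromide 7 then gives the C1-geranylated silane, 1,5-digeranyl-4-methoxy-8,8-dimethyl-7-prenyl-3-(trimethylsilyl)bicyclo[3.3.1]non-3-ene-2,9-dione F2. TBAF in THF at 0 °C removes the vinylic silyl group and the route is rejoined at 18.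

Step 1. Enantioface control may erode because the acetal Grignard reagent is delivered in THF and carries coordinating oxygens, which can displace the diphosphine from copper and open an unselective background addition. The fallback sets out from 1 and uses a plain alkyl Grignard reagent in ether, 3-methylbut-3-en-1-ylmagnesium bromide F3, made from 4-bromo-2-methylbut-1-ene and Mg in Et2O. The same CuBr·SMe2/diphosphine system in t-BuOMe at −78 °C, followed by MeI and DMPU, should give (R)-2,2-dimethyl-3-(3-methylbut-3-en-1-yl)cyclopentan-1-one F4, which has the same spatial arrangement at C7. RhCl3·3H2O (cat.) in EtOH at 70 °C then moves the 1,1-disubstituted double bond into the more stable trisubstituted position, and the route is rejoined at 6 without steps 2 and 3.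

Step 6. The iodane may be diverted: iodine can stay bound at C3 as an unreactive iodonium ylide, C1 can be captured by methoxide or by the C9 oxygen (α-oxygenation or epoxide closure), or the aldolate can cleave by retro-aldol reaction under KOH. The fallback sets out from 13 and places the leaving group on C1 in a separate operation. TMSOTf and Et3N (CH2Cl2, 0 °C) should give the tris(trimethylsilyl) derivative with a C9 silyl ether and a C1=C2/C3=C4 bis(silyloxy)diene, (2R,3aS,7aR)-3a-geranyl-1,1-dimethyl-2-prenyl-4,6,7a-tris(trimethylsilyloxy)-2,3,3a,7a-tetrahydro-1H-indene F5. NBS (THF, −78 °C) brominates such dienes at the terminal carbon and, after aqueous work-up, gives the C1 bromide, 7-bromo-3a-geranyl-4-hydroxy-1,1-dimethyl-2-prenyl-7a-(trimethylsilyloxy)-1,2,3,3a,7,7a-hexahydro-6H-inden-6-one F6. TBAF (THF, −20 °C) frees the C9 alkoxide, which expels bromide with 1,2-shift of C8 (halohydrin-type semipinacol rearrangement), and the route is rejoined at 15.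

**Further compounds**

F1 | step 8 | (1S,5S,7R)-5-[(2E)-3,7-dimethylocta-2,6-dien-1-yl]-4-methoxy-8,8-dimethyl-7-(3-methylbut-2-en-1-yl)-3-(trimethylsilyl)bicyclo[3.3.1]non-3-ene-2,9-dione | CC(C)=CCC/C(C)=C/C[C@]12C[C@@H](CC=C(C)C)C(C)(C)[C@H](C(=O)C([Si](C)(C)C)=C1OC)C2=O
F2 | step 8 | 1,5-bis[(2E)-3,7-dimethylocta-2,6-dien-1-yl]-4-methoxy-8,8-dimethyl-7-(3-methylbut-2-en-1-yl)-3-(trimethylsilyl)bicyclo[3.3.1]non-3-ene-2,9-dione (configuration as in 18) | CC(C)=CCC/C(C)=C/C[C@]12C[C@@H](CC=C(C)C)C(C)(C)[C@](C/C=C(\C)CCC=C(C)C)(C(=O)C([Si](C)(C)C)=C1OC)C2=O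
F3 | step 1 | 3-methylbut-3-en-1-ylmagnesium bromide | C=C(C)CC[Mg]Br
F4 | step 1 | (R)-2,2-dimethyl-3-(3-methylbut-3-en-1-yl)cyclopentan-1-one | O=C1CC[C@@H](CCC(C)=C)C1(C)C
F5 | step 6 | (2R,3aS,7aR)-3a-[(2E)-3,7-dimethylocta-2,6-dien-1-yl]-1,1-dimethyl-2-(3-methylbut-2-en-1-yl)-4,6,7a-tris(trimethylsilyloxy)-2,3,3a,7a-tetrahydro-1H-indene | CC(C)=CCC/C(C)=C/C[C@@]12C[C@@H](CC=C(C)C)C(C)(C)[C@]1(O[Si](C)(C)C)C=C(O[Si](C)(C)C)C=C2O[Si](C)(C)C
F6 | step 6 | 7-bromo-3a-[(2E)-3,7-dimethylocta-2,6-dien-1-yl]-4-hydroxy-1,1-dimethyl-2-(3-methylbut-2-en-1-yl)-7a-(trimethylsilyloxy)-1,2,3,3a,7,7a-hexahydro-6H-inden-6-one (configuration as in 13, C7 epimers) | CC(C)=CCC/C(C)=C/C[C@@]12C[C@@H](CC=C(C)C)C(C)(C)[C@]1(O[Si](C)(C)C)C(Br)C(=O)C=C2O
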